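**Plan**

1. Numbering (3,7-dioxabicyclo[3.3.0]octane, Ar = 3,4-dimethoxyphenyl): C1 carbinol bridgehead, C2 ArCH next to it, O3, C4 CH2, C5 bridgehead CH, C6 ArCH, O7, C8 CH2; ring A = C1–C5–C6–O7–C8, ring B = C1–C2–O3–C4–C5.
2. Enabling feature: in ring B, O3 lies between an aryl-bearing methine (C2) and a methylene (C4), and C1 carries oxygen. Ring B is therefore an oxygen-expanded cyclobutanone C1–C2–C4(=O)–C5 fused to ring A at C1–C5, the adduct of an arylketene (C2, C4) and the C1=C5 enol ether of a ring-A furan-3-one.
3. Retrosynthetic cuts, in order: O3–C4 (ether from lactone), C2–O3 (Baeyer–Villiger oxygen), C4–C5 together with C1–C2 (ketene [2+2]), then O7–C8 and C5–C6 of ring A.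
4. Forward: propargylation of veratraldehyde joins C5–C6; gold-catalysed alkyne oxidation closes ring A at O7–C8; enol silylation; the [2+2] closes the cyclobutanone; peracid converts it into the ring-B lactone; reduction, desilylation and etherification give ring B as the cyclic ether.
5. Stereochemistry: C6 from the chiral phosphoric acid catalyst; C1 and C5 from ketene attack on the ring-A face opposite the C6 aryl; C2 from the endo preference of the ketene aryl; oxygen insertion and the last ring closure proceed with retention at C2.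

Key step: step 5

Assumption: the S antipode of the phosphoric acid is taken to give the S carbinol (the R catalyst/R carbinol pairing usual for aryl aldehydes); if the first batch shows the opposite sense, the other catalyst antipode is used.

**Route**

Step 1
Reactants: 1 veratraldehyde; 2 allenylboronic acid pinacol ester
Product: 3 (S)-1-(3,4-dimethoxyphenyl)but-3-yn-1-ol
Conditions: 2 (1.5 equiv), (S)-TRIP [(S)-3,3'-bis(2,4,6-triisopropylphenyl)-1,1'-binaphthyl-2,2'-diyl hydrogen phosphate] (10 mol%), 4 Å MS, toluene, 0 °C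
Reagents that add atoms: none
Why: Chiral phosphoric acid-catalysed propargylboration, in which the acid-activated allenylboronate adds through a closed six-membered transition state with SE2' transposition, so the catalyst selects the aldehyde face and sets C6 as S.

Step 2
Reactants: 3 (S)-1-(3,4-dimethoxyphenyl)but-3-yn-1-ol
Product: 4 (S)-5-(3,4-dimethoxyphenyl)dihydrofuran-3(2H)-one
Conditions: Ph3PAuNTf2 (5 mol%), 8-methylquinoline N-oxide (1.5 equiv), ClCH2CH2Cl, rt, no added acid
Reagents that add atoms: 8-methylquinoline N-oxide, Cc1cccc2ccc[n+]([O-])c12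
Why: Gold-catalysed oxidative cyclisation of a homopropargylic alcohol, in which the N-oxide delivers oxygen to the internal alkyne carbon (C1) and the hydroxyl closes on the terminal carbon by O–H insertion (O7–C8); the carbinol C–O bond is untouched so C6 is retained, and the acid-free variant spares the electron-rich benzylic alcohol.

Step 3
Reactants: 4 (S)-5-(3,4-dimethoxyphenyl)dihydrofuran-3(2H)-one
Product: 6 (S)-tert-butyl{[5-(3,4-dimethoxyphenyl)-2,5-dihydrofuran-3-yl]oxy}dimethylsilane, via potassium enolate 5 (not isolated)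
Conditions: KN(SiMe3)2 (1.1 equiv, added last), TBSCl, THF, −78 °C
Reagents that add atoms: tert-butyldimethylsilyl chloride, CC(C)(C)[Si](C)(C)Cl
Why: Kinetic enolate trapping, in which the amide base should remove a C5 proton and not a C8 proton because deprotonation next to the ring oxygen is slowed by lone-pair repulsion (as in enol triflate formation from 3-oxo-tetrahydrofurans and 3-oxo-pyrrolidines), and cold in situ O-silylation fixes the C1=C5 enol ether before equilibration or β-elimination.

Step 4
Reactants: 7 (3,4-dimethoxyphenyl)acetic acid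
Product: 8 (3,4-dimethoxyphenyl)acetyl chloride
Conditions: (COCl)2, DMF (cat.), CH2Cl2, 0 °C → rt; used crude
Reagents that add atoms: oxalyl chloride, ClC(=O)C(=O)Cl
Why: Acyl chloride formation through the Vilsmeier-type chloroiminium catalyst, under which the veratryl ring and the benzylic methylene are inert.

Step 5
Reactants: 6 (S)-tert-butyl{[5-(3,4-dimethoxyphenyl)-2,5-dihydrofuran-3-yl]oxy}dimethylsilane; 8 (3,4-dimethoxyphenyl)acetyl chloride
Product: 10 (1S,4S,5R,7S)-1-(tert-butyldimethylsilyloxy)-4,7-bis(3,4-dimethoxyphenyl)-3-oxabicyclo[3.2.0]heptan-6-one, via (3,4-dimethoxyphenyl)ketene 9 (not isolated)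
Conditions: 8 (2.5 equiv), Et3N (2.4 equiv, syringe pump over several hours), toluene, 60 °C
Reagents that add atoms: none
Why: Slow dehydrochlorination of 8 releases ketene 9, whose electrophilic central carbon (future C4) is attacked by the nucleophilic enol ether carbon C5 while its aryl-bearing carbon (future C2) bonds to the silyloxy carbon C1 in an asynchronous thermal [2+2] cycloaddition, the polarity match fixing this regiochemistry. The closest known reaction type is the ketene–silyl enol ether cycloaddition to 3-silyloxycyclobutanones, together with the endo-selective addition of monosubstituted ketenes to cycloalkenes. The cyclobutanone ring closes by bimolecular cycloaddition, its second bond (C1–C2) forming as a 4-exo-trig collapse of the enolate carbon onto the silyloxy-stabilised cationic carbon. C1 and C5 are controlled by the C6 stereocentre, because the allylic aryl group shields its own face of the nearly flat dihydrofuran and the ketene adds to the other one, leaving OTBS, H-5 and the C6 aryl cis to one another. C2 is controlled by the ketene geometry: it approaches crosswise with its hydrogen towards the alkene, and the twist that closes the ring swings the aryl to the concave side, cis to C8 and trans to OTBS. The step needs facial, regio- and endo selectivity and suppression of ketene dimerisation; the first three rest on the C6 aryl, the enol ether polarisation and the ketene approach, and the last on slow ketene release into the enol ether solution, with the amine kept substoichiometric to 8 so that the acidic C2–H of 10 is not epimerised.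

Step 6
Reactants: 10 (1S,4S,5R,7S)-1-(tert-butyldimethylsilyloxy)-4,7-bis(3,4-dimethoxyphenyl)-3-oxabicyclo[3.2.0]heptan-6-one
Product: 11 (1S,2S,5R,6S)-1-(tert-butyldimethylsilyloxy)-2,6-bis(3,4-dimethoxyphenyl)-3,7-dioxabicyclo[3.3.0]octan-4-one (target numbering)
Conditions: mCPBA, NaHCO3, CH2Cl2, 0 °C
Reagents that add atoms: 3-chloroperoxybenzoic acid, OOC(=O)c1cccc(Cl)c1
Why: Baeyer–Villiger oxidation of a strained cyclobutanone, in which the electron-rich benzylic C2 (one β-oxygen) should migrate in preference to C5 (two β-oxygens) with retention, inserting O3 between C4 and C2, while buffer and low temperature protect the dimethoxyarenes and the silyl ether.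

Step 7
Reactants: 11 (1S,2S,5R,6S)-1-(tert-butyldimethylsilyloxy)-2,6-bis(3,4-dimethoxyphenyl)-3,7-dioxabicyclo[3.3.0]octan-4-one
Product: 12 (S)-[(3S,4R,5S)-3-(tert-butyldimethylsilyloxy)-5-(3,4-dimethoxyphenyl)-4-(hydroxymethyl)oxolan-3-yl](3,4-dimethoxyphenyl)methanol
Conditions: LiAlH4, THF, 0 °C
Reagents that add atoms: none
Why: Hydride reduction of a lactone to the 1,4-diol, which leaves the C2–O3 bond and every stereocentre intact; a silyl shift between the oxygens would be harmless because silicon is removed next.

Step 8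
Reactants: 12 (S)-[(3S,4R,5S)-3-(tert-butyldimethylsilyloxy)-5-(3,4-dimethoxyphenyl)-4-(hydroxymethyl)oxolan-3-yl](3,4-dimethoxyphenyl)methanol
Product: 13 (3S,4R,5S)-5-(3,4-dimethoxyphenyl)-3-[(S)-(3,4-dimethoxyphenyl)(hydroxy)methyl]-4-(hydroxymethyl)oxolan-3-ol
Conditions: Bu4NF, THF, rt → 40 °C
Reagents that add atoms: none
Why: Fluoride-induced silyl ether cleavage driven by Si–F bond formation; removing silicon before ring closure rules out alkoxide-triggered silyl migration onto the C2 oxygen in the last step.

Step 9
Reactants: 13 (3S,4R,5S)-5-(3,4-dimethoxyphenyl)-3-[(S)-(3,4-dimethoxyphenyl)(hydroxy)methyl]-4-(hydroxymethyl)oxolan-3-ol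
Product: 15 (1S,2S,5R,6S)-2,6-bis(3,4-dimethoxyphenyl)-3,7-dioxabicyclo[3.3.0]octan-1-ol, via primary tosylate 14 (not isolated)
Conditions: TsCl (1.1 equiv), pyridine, CH2Cl2, 0 °C; then NaH, THF, 0 °C → rt
Reagents that add atoms: none
Why: Selective sulfonylation of the only primary hydroxyl followed by intramolecular Williamson etherification (5-exo-tet) by the C2 alkoxide, in which the C2–O bond is never broken so the endo aryl configuration is kept, and the tertiary C1 alkoxide could only give a strained oxetane (4-exo-tet), which is far slower.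

**Compound list**

1 | veratraldehyde (3,4-dimethoxybenzaldehyde) | COc1ccc(C=O)cc1OC | starting material
2 | allenylboronic acid pinacol ester | C=C=CB1OC(C)(C)C(C)(C)O1 | starting material
3 | (S)-1-(3,4-dimethoxyphenyl)but-3-yn-1-ol | C#CC[C@H](O)c1ccc(OC)c(OC)c1 | intermediate
4 | (S)-5-(3,4-dimethoxyphenyl)dihydrofuran-3(2H)-one | COc1ccc([C@H]2OCC(=O)C2)cc1OC | intermediate
5 | potassium (S)-5-(3,4-dimethoxyphenyl)-2,5-dihydrofuran-3-olate (formed in the flask) | COc1ccc([C@H]2OCC([O-])=C2)cc1OC.[K+] | intermediate
6 | (S)-tert-butyl{[5-(3,4-dimethoxyphenyl)-2,5-dihydrofuran-3-yl]oxy}dimethylsilane (C1=C5 silyl enol ether) | COc1ccc([C@H]2OCC(O[Si](C)(C)C(C)(C)C)=C2)cc1OC | intermediate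
7 | (3,4-dimethoxyphenyl)acetic acid | COc1ccc(CC(O)=O)cc1OC | starting material
8 | (3,4-dimethoxyphenyl)acetyl chloride | COc1ccc(CC(Cl)=O)cc1OC | intermediate
9 | (3,4-dimethoxyphenyl)ketene (formed in the flask) | COc1ccc(C=C=O)cc1OC | intermediate
10 | (1S,4S,5R,7S)-1-(tert-butyldimethylsilyloxy)-4,7-bis(3,4-dimethoxyphenyl)-3-oxabicyclo[3.2.0]heptan-6-one (OTBS, H-5 and C6 aryl on one face; C2 aryl endo, cis to C8) | COc1ccc([C@H]2OC[C@@]3(O[Si](C)(C)C(C)(C)C)[C@@H]2C(=O)[C@H]3c2ccc(OC)c(OC)c2)cc1OC | intermediate
11 | (1S,2S,5R,6S)-1-(tert-butyldimethylsilyloxy)-2,6-bis(3,4-dimethoxyphenyl)-3,7-dioxabicyclo[3.3.0]octan-4-one (target numbering) | COc1ccc([C@H]2OC[C@@]3(O[Si](C)(C)C(C)(C)C)[C@@H]2C(=O)O[C@H]3c2ccc(OC)c(OC)c2)cc1OC | intermediate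
12 | (S)-[(3S,4R,5S)-3-(tert-butyldimethylsilyloxy)-5-(3,4-dimethoxyphenyl)-4-(hydroxymethyl)oxolan-3-yl](3,4-dimethoxyphenyl)methanol | COc1ccc([C@H]2OC[C@](O[Si](C)(C)C(C)(C)C)([C@@H](O)c3ccc(OC)c(OC)c3)[C@@H]2CO)cc1OC | intermediate
13 | (3S,4R,5S)-5-(3,4-dimethoxyphenyl)-3-[(S)-(3,4-dimethoxyphenyl)(hydroxy)methyl]-4-(hydroxymethyl)oxolan-3-ol | COc1ccc([C@H]2OC[C@](O)([C@@H](O)c3ccc(OC)c(OC)c3)[C@@H]2CO)cc1OC | intermediate
14 | {(2S,3R,4S)-2-(3,4-dimethoxyphenyl)-4-[(S)-(3,4-dimethoxyphenyl)(hydroxy)methyl]-4-hydroxyoxolan-3-yl}methyl 4-methylbenzenesulfonate (formed in the flask) | COc1ccc([C@H]2OC[C@](O)([C@@H](O)c3ccc(OC)c(OC)c3)[C@@H]2COS(=O)(=O)c4ccc(C)cc4)cc1OC | intermediate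
15 | (1S,2S,5R,6S)-2,6-bis(3,4-dimethoxyphenyl)-3,7-dioxabicyclo[3.3.0]octan-1-ol | COc1ccc([C@H]2OC[C@@]3(O)[C@@H]2CO[C@H]3c2ccc(OC)c(OC)c2)cc1OC | target

**Step count and risks**

Total steps: 9. Longest linear sequence: 8 (steps 1–3 and 5–9 from veratraldehyde 1); step 4 is the one-step side branch.

Steps most likely to fail:

1. Step 5. The ketene may dimerise faster than it adds to the hindered trisubstituted enol ether. Silicon may also transfer to the enolate oxygen in the dipolar adduct, giving open-chain acylation instead of ring closure, and amine-mediated epimerisation at C2 may erode endo control. The fallback sets out from 6 and uses a more electrophilic chloro(aryl)ketene, with the C2 configuration set afterwards by protonation. 3,4-Dimethoxymandelic acid F1 would be converted with SOCl2 (cat. DMF) into 2-chloro-2-(3,4-dimethoxyphenyl)acetyl chloride F2. With Et3N in the presence of 6 this should give chloro(3,4-dimethoxyphenyl)ketene F3 and, by the same bond-forming mode, the 7-chloro-7-aryl cyclobutanone F4 (either C2 epimer serves). Zn in AcOH/THF at 0 °C would then remove chlorine; protonation of the zinc enolate is expected from the convex face, which again places the aryl endo. The route is rejoined at 10.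

2. Step 3. Proton removal at C8 may compete, giving a mixture of enol ether regioisomers, or the C5 enolate may open by β-elimination of the ring oxygen. The fallback sets out from 1 and forms the C1=C5 double bond by ring-closing metathesis, so that no enolisation of a cyclic ketone is involved. Enantioselective vinyl transfer to 1 (Zn(CH=CH2)2, chiral amino alcohol ligand) would give (S)-1-(3,4-dimethoxyphenyl)prop-2-en-1-ol F5. O-Alkylation with bromoacetic acid (NaH, THF) would give (S)-2-{[1-(3,4-dimethoxyphenyl)prop-2-en-1-yl]oxy}acetic acid F6, and TBSCl/imidazole its tert-butyldimethylsilyl ester F7. Petasis methylenation (Cp2TiMe2, toluene, 65 °C) would turn the silyl ester into the 2-silyloxyallyl ether F8. Ring-closing metathesis with the second-generation Grubbs catalyst (H2IMes)(PCy3)Cl2Ru=CHPh in benzene at 60 °C should then close ring A with loss of ethene. The route is rejoined at 6.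

3. Step 6. The peracid may attack the dimethoxyarenes, or C5 may migrate in place of C2. The fallback sets out from 10 and inserts the oxygen photochemically. Irradiation (λ > 300 nm, THF–H2O) should cleave the C4–C2 bond on the benzylic side (Norrish α-cleavage). The acyl–benzyl biradical should reclose through oxygen to the ring-expanded oxacarbene with retention at C2, and water should trap it as the ring-B lactol F9. NaBH4 in MeOH would reduce the lactol to the diol. The route is rejoined at 12, bypassing 11.

Further compounds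
F1 | step 5 | 3,4-dimethoxymandelic acid (racemic, commercial) | COc1ccc(C(O)C(O)=O)cc1OC
F2 | step 5 | 2-chloro-2-(3,4-dimethoxyphenyl)acetyl chloride | COc1ccc(C(Cl)C(Cl)=O)cc1OC
F3 | step 5 | chloro(3,4-dimethoxyphenyl)ketene | COc1ccc(C(Cl)=C=O)cc1OC
F4 | step 5 | (1S,4S,5R)-7-chloro-1-(tert-butyldimethylsilyloxy)-4,7-bis(3,4-dimethoxyphenyl)-3-oxabicyclo[3.2.0]heptan-6-one (C7 epimers) | COc1ccc([C@H]2OC[C@@]3(O[Si](C)(C)C(C)(C)C)[C@@H]2C(=O)C3(Cl)c2ccc(OC)c(OC)c2)cc1OC
F5 | step 3 | (S)-1-(3,4-dimethoxyphenyl)prop-2-en-1-ol | C=C[C@H](O)c1ccc(OC)c(OC)c1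
F6 | step 3 | (S)-2-{[1-(3,4-dimethoxyphenyl)prop-2-en-1-yl]oxy}acetic acid | C=C[C@H](OCC(O)=O)c1ccc(OC)c(OC)c1
F7 | step 3 | tert-butyldimethylsilyl (S)-2-{[1-(3,4-dimethoxyphenyl)prop-2-en-1-yl]oxy}acetate | C=C[C@H](OCC(=O)O[Si](C)(C)C(C)(C)C)c1ccc(OC)c(OC)c1
F8 | step 3 | (S)-tert-butyl[(3-{[1-(3,4-dimethoxyphenyl)prop-2-en-1-yl]oxy}prop-1-en-2-yl)oxy]dimethylsilane | C=C[C@H](OCC(=C)O[Si](C)(C)C(C)(C)C)c1ccc(OC)c(OC)c1
F9 | step 6 | (1S,2S,5R,6S)-1-(tert-butyldimethylsilyloxy)-2,6-bis(3,4-dimethoxyphenyl)-3,7-dioxabicyclo[3.3.0]octan-4-ol (lactol, C4 anomers; target numbering) | COc1ccc([C@H]2OC[C@@]3(O[Si](C)(C)C(C)(C)C)[C@@H]2C(O)O[C@H]3c2ccc(OC)c(OC)c2)cc1OC
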